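Ring A (C1–C5, C10; labdane locants) is cut at C1–C10 and C2–C3, so that C1–C2 arrive as one two-carbon unit. The key step exploits that quaternary C10 adjoins C9, a ring B ketone in the precursor, and stands 1,4 to C3, an aldehyde there: in a Schweizer annulation the regiodefined C9–C10 enolate adds to vinyltriphenylphosphonium bromide and the ylide closes ring A by intramolecular Wittig reaction. The precursor is a monocyclic silyl enol ether from (R)-carvone, whose C7 acetoxy group controls C5 and C10 and supplies the C7 oxygen. The side chain comes by cross-metathesis; the 1,2-dioxepine is closed last with hydrogen peroxide.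

Key step: step 3

Remark: labdane locants are used throughout (normal series: 5α-H, 9α-H, 10β-CH3); the hemiperoxyacetal carbon C15 is taken to equilibrate by ring opening, and the target epimer (15R) is assumed to be the thermodynamic one.

Step 1
Reactants: 1 (R)-carvone
Product: 4 (1R)-4-methyl-5-oxocyclohex-3-en-1-yl acetate, via methoxy hydroperoxide 2 (not isolated), via peracetate 3 (not isolated)
Conditions: O3, CH2Cl2/MeOH, −78 °C; then Ac2O, Et3N, DMAP (cat.), 0 °C
Reagents that add atoms: ozone, [O-][O+]=O; methanol, CO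
Why: Ozonolysis of the electron-rich isopropenyl group in methanol (the enone C=C is deactivated) should give 2, and its peracetate 3 should undergo Criegee rearrangement with migration of the ring carbon under retention, so that the isopropenyl group becomes an acetoxy group whose acetyl carbons are the former isopropenyl carbons and whose carbonyl oxygen comes from methanol.

Step 2
Reactants: 4 (1R)-4-methyl-5-oxocyclohex-3-en-1-yl acetate; 5 trimethyl[(2-methylprop-1-en-1-yl)oxy]silane
Product: 6 (1R,5R)-4-methyl-5-(2-methyl-1-oxopropan-2-yl)-3-[(trimethylsilyl)oxy]cyclohex-3-en-1-yl acetate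
Conditions: Me3SiNTf2 (5 mol %, from HNTf2), CH2Cl2, −78 °C, slow addition of 5; Et3N quench, non-aqueous work-up
Reagents that add atoms: none
Why: Mukaiyama–Michael addition should deliver the enol silane carbon (future C4) to the enone β-carbon (C5) anti to the C7 acetoxy group by axial attack on the half-chair (trans-3,5 product), with silyl transfer to the C9 oxygen that fixes the C9–C10 enolate regiochemistry.

Step 3
Reactants: 6 (1R,5R)-4-methyl-5-(2-methyl-1-oxopropan-2-yl)-3-[(trimethylsilyl)oxy]cyclohex-3-en-1-yl acetate; 7 triphenyl(vinyl)phosphonium bromide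
Product: 10 (3R,4aS,8aS)-5,5,8a-trimethyl-1-oxo-1,2,3,4,4a,5,8,8a-octahydronaphthalen-3-yl acetate, via sulfonium enolate 8 (not isolated), via phosphorus ylide 9 (not isolated)
Conditions: 7 (1.5 equiv), (Me2N)3S+ Me3SiF2− (TASF, 1.1 equiv, slow addition), MeCN/THF, −40 °C → rt
Reagents that add atoms: none
Why: Fluoride converts the enol silane into the regiodefined C9–C10 enolate 8, whose C10 adds to the vinylphosphonium salt (conjugate addition, C1–C10 bond) to give ylide 9, and intramolecular Wittig olefination of the C3 aldehyde then forms the C2–C3 bond as a C2=C3 alkene and closes ring A. The closest known reaction type is the Schweizer annulation (conjugate addition to vinyltriphenylphosphonium bromide followed by intramolecular Wittig reaction), used here as an anionic [4+2] ring construction. Ring A closes in a six-membered mode by attack of the ylide carbon on the aldehyde carbon (6-exo-trig) and loss of triphenylphosphine oxide to the cis ring alkene. The new quaternary stereocenter C10 is controlled by C5: A(1,2) strain with the C10 methyl makes the bulky C5 substituent pseudoaxial, so the electrophile enters anti to it, which places C1 trans to C4 and leads to the trans ring fusion. The step needs C- over O-alkylation and conjugate addition over aldol reaction or acetate elimination; this should be secured by the regiospecific enolate (no C8 enolate, so the C7 acetate is not eliminated), by the non-enolizable neopentyl C3 aldehyde and by the excess of the highly electrophilic vinylphosphonium salt.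

Step 4
Reactants: 10 (3R,4aS,8aS)-5,5,8a-trimethyl-1-oxo-1,2,3,4,4a,5,8,8a-octahydronaphthalen-3-yl acetate
Product: 11 (3R,4aS,8aS)-5,5,8a-trimethyl-1-oxodecahydronaphthalen-3-yl acetate
Conditions: H2 (1 atm), Pd/C, EtOAc, rt
Reagents that add atoms: none
Why: Catalytic hydrogenation should saturate the only C=C bond (C2=C3), while the ketone and the acetate are inert.

Step 5
Reactants: 11 (3R,4aS,8aS)-5,5,8a-trimethyl-1-oxodecahydronaphthalen-3-yl acetate
Product: 12 (3R,4aS,8aS)-5,5,8a-trimethyl-1-(prop-2-en-1-yl)decahydronaphthalene-1,3-diol (14,15,16,17-tetranorlabd-12-ene-7α,9-diol; C9 epimers)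
Conditions: CH2=CHCH2MgBr (3.5 equiv), THF, −78 °C → rt; aq. NH4Cl
Reagents that add atoms: allylmagnesium bromide, C=CC[Mg]Br
Why: Grignard 1,2-addition of the allyl reagent to the hindered C9 ketone is fast and the excess reagent cleaves the acetate; the C9 configuration is of no consequence because C9 becomes sp2 in step 6.

Step 6
Reactants: 12 (3R,4aS,8aS)-5,5,8a-trimethyl-1-(prop-2-en-1-yl)decahydronaphthalene-1,3-diol
Product: 14 (4aS,8aS)-4a,8,8-trimethyl-4-(prop-2-en-1-yl)-4a,5,6,7,8,8a-hexahydronaphthalen-2(1H)-one (14,15,16,17-tetranorlabda-8,12-dien-7-one), via ketol 13 (not isolated)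
Conditions: Dess–Martin periodinane, CH2Cl2, rt; then TsOH·H2O (cat.), benzene, 80 °C
Reagents that add atoms: none
Why: Dess–Martin oxidation of the secondary C7 alcohol (the tertiary C9 alcohol is inert) should give ketol 13, and acid-catalysed dehydration of this tertiary β-hydroxy ketone gives the conjugated enone, as in the dehydration step of a Robinson annulation.

Step 7
Reactants: 14 (4aS,8aS)-4a,8,8-trimethyl-4-(prop-2-en-1-yl)-4a,5,6,7,8,8a-hexahydronaphthalen-2(1H)-one
Product: 16 17-hydroxy-14,15,16-trinorlabd-12-en-7-one (9α-H; C8 epimers), via lithium enolate 15 (not isolated)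
Conditions: Li (2.2 equiv), NH3(l)/THF, t-BuOH (1 equiv), −78 °C; NH3 removed; then CH2O (gas), THF, −78 °C; aq. NH4Cl
Reagents that add atoms: formaldehyde, C=O
Why: Dissolving-metal (Birch-type) reduction of the enone should give the C7–C8 lithium enolate 15 regiospecifically with axial protonation at C9 (9α-H, side chain equatorial), and the enolate is trapped at C8 by formaldehyde (reductive aldol hydroxymethylation).

Step 8
Reactants: 16 17-hydroxy-14,15,16-trinorlabd-12-en-7-one
Product: 18 14,15,16-trinorlabda-8(17),12-dien-7-one, via mesylate 17 (not isolated)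
Conditions: MsCl, Et3N, CH2Cl2, 0 °C; then DBU, 0 °C
Reagents that add atoms: none
Why: Mesylation of the primary alcohol and E1cB elimination of the β-mesyloxy ketone should give the α-methylene ketone and remove the C8 stereocenter.

Step 9
Reactants: 18 14,15,16-trinorlabda-8(17),12-dien-7-one
Product: 19 14,15,16-trinorlabda-8(17),12-dien-7β-ol
Conditions: NaBH4, CeCl3·7H2O, MeOH, −78 °C
Reagents that add atoms: none
Why: Luche reduction gives 1,2-reduction of the enone, and axial delivery of hydride from the α face should give the equatorial 7β-alcohol (7S).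

Step 10
Reactants: 20 methyl 4,4-dimethoxybutanoate
Product: 21 4,4-dimethoxybutanal
Conditions: i-Bu2AlH (1.05 equiv), CH2Cl2, −78 °C; aq. Rochelle salt
Reagents that add atoms: none
Why: Partial reduction of the ester at −78 °C stops at the aldehyde through the stable tetrahedral aluminium hemiacetal.

Step 11
Reactants: 21 4,4-dimethoxybutanal
Product: 22 4,4-dimethoxy-2-methylidenebutanal
Conditions: aq. CH2O (37%), pyrrolidine (10 mol %), propionic acid (10 mol %), i-PrOH, 45 °C
Reagents that add atoms: formaldehyde, C=O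
Why: Amine-catalysed α-methylenation (Mannich condensation and elimination) of the aldehyde should proceed without touching the acetal in the weakly acidic medium.

Step 12
Reactants: 19 14,15,16-trinorlabda-8(17),12-dien-7β-ol; 22 4,4-dimethoxy-2-methylidenebutanal
Product: 23 7β-hydroxy-15,15-dimethoxylabda-8(17),12E-dien-16-al
Conditions: second-generation Hoveyda–Grubbs catalyst (5 mol %), 22 (3 equiv), CH2Cl2, 40 °C
Reagents that add atoms: none
Why: Olefin cross-metathesis should join the unhindered monosubstituted allyl alkene to the α-substituted acrolein with loss of ethene, the hindered 1,1-disubstituted C8=C17 alkene being inert, and give the thermodynamically preferred E trisubstituted enal.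

Step 13
Reactants: 23 7β-hydroxy-15,15-dimethoxylabda-8(17),12E-dien-16-al
Product: 24 15,15-dimethoxy-7β,16-bis(trimethylsilyloxy)labda-8(17),11E,13(16)E-triene
Conditions: Me3SiCl (3 equiv), Et3N (4 equiv), ZnCl2 (cat.), benzene, 40 °C
Reagents that add atoms: chlorotrimethylsilane, C[Si](C)(C)Cl
Why: Soft vinylogous enolization at the γ-carbon C11 and O-silylation should give the 1-silyloxy-1,3-diene (the C7 hydroxyl is silylated as well), with the bulky C9 substituent trans to C13 on the new C11=C12 bond.

Step 14
Reactants: 24 15,15-dimethoxy-7β,16-bis(trimethylsilyloxy)labda-8(17),11E,13(16)E-triene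
Product: 26 11-bromo-7β-hydroxylabda-8(17),12E-diene-15,16-dial (C11 epimers), via bromo acetal 25 (not isolated)
Conditions: NBS (1.05 equiv), THF, −78 °C; then aq. HCl (0.5 M), THF, 0 °C
Reagents that add atoms: N-bromosuccinimide, O=C1CCC(=O)N1Br; water, O
Why: Vinylogous (γ-selective) electrophilic bromination of the silyl dienol ether through its s-trans conformer should regenerate the enal with E geometry, and mild aqueous acid then removes the silyl ether and the dimethyl acetal.

Step 15
Reactants: 26 11-bromo-7β-hydroxylabda-8(17),12E-diene-15,16-dial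
Product: 28 CNP0269954.2, (11S,15R)-11,15-epidioxy-7β,15-dihydroxylabda-8(17),12E-dien-16-al, via hydroperoxy dial 27 (not isolated)
Conditions: H2O2 (anhydrous, Et2O solution, 10 equiv), AgOCOCF3 (1.2 equiv), Et2O, 0 °C, dark
Reagents that add atoms: hydrogen peroxide, OO
Why: Silver-assisted substitution of the allylic bromide by hydrogen peroxide should give hydroperoxide 27, which adds to the C15 aldehyde to form the seven-membered peroxyhemiacetal (the E double bond keeps C16 out of reach); C11 is set by entry of the peroxide anti to the quaternary C10 on the conformer in which C9–H eclipses the allylic plane, and C15 by equilibration.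

Compound list
1 | (R)-carvone, (5R)-2-methyl-5-(prop-1-en-2-yl)cyclohex-2-en-1-one | CC1=CC[C@@H](C(C)=C)CC1=O | starting material
2 | (5R)-5-(1-hydroperoxy-1-methoxyethyl)-2-methylcyclohex-2-en-1-one (side-chain epimers) | CC1=CC[C@@H](C(C)(OC)OO)CC1=O | intermediate
3 | (5R)-5-[1-(acetylperoxy)-1-methoxyethyl]-2-methylcyclohex-2-en-1-one (side-chain epimers) | CC1=CC[C@@H](C(C)(OC)OOC(C)=O)CC1=O | intermediate
4 | (1R)-4-methyl-5-oxocyclohex-3-en-1-yl acetate | CC1=CC[C@@H](OC(C)=O)CC1=O | intermediate
5 | trimethyl[(2-methylprop-1-en-1-yl)oxy]silane | CC(C)=CO[Si](C)(C)C | starting material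
6 | (1R,5R)-4-methyl-5-(2-methyl-1-oxopropan-2-yl)-3-[(trimethylsilyl)oxy]cyclohex-3-en-1-yl acetate | CC1=C(O[Si](C)(C)C)C[C@H](OC(C)=O)C[C@H]1C(C)(C)C=O | intermediate
7 | triphenyl(vinyl)phosphonium bromide | C=C[P+](c1ccccc1)(c1ccccc1)c1ccccc1.[Br-] | starting material
8 | tris(dimethylamino)sulfonium C9–C10 enolate derived from 6 | CC1=C([O-])C[C@H](OC(C)=O)C[C@H]1C(C)(C)C=O.CN(C)[S+](N(C)C)N(C)C | intermediate
9 | (1R,3S,4S)-4-methyl-3-(2-methyl-1-oxopropan-2-yl)-5-oxo-4-[2-(triphenylphosphoranylidene)ethyl]cyclohexyl acetate | O=CC(C)(C)[C@@H]1C[C@@H](OC(C)=O)CC(=O)[C@@]1(C)CC=P(c1ccccc1)(c1ccccc1)c1ccccc1 | intermediate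
10 | (3R,4aS,8aS)-5,5,8a-trimethyl-1-oxo-1,2,3,4,4a,5,8,8a-octahydronaphthalen-3-yl acetate | O=C1C[C@H](OC(C)=O)C[C@H]2C(C)(C)C=CC[C@]12C | intermediate
11 | (3R,4aS,8aS)-5,5,8a-trimethyl-1-oxodecahydronaphthalen-3-yl acetate | O=C1C[C@H](OC(C)=O)C[C@H]2C(C)(C)CCC[C@]12C | intermediate
12 | (3R,4aS,8aS)-5,5,8a-trimethyl-1-(prop-2-en-1-yl)decahydronaphthalene-1,3-diol (C1 epimers) | C=CCC1(O)C[C@H](O)C[C@H]2C(C)(C)CCC[C@]12C | intermediate
13 | (4aS,8aS)-4-hydroxy-4a,8,8-trimethyl-4-(prop-2-en-1-yl)octahydronaphthalen-2(1H)-one (C4 epimers) | C=CCC1(O)CC(=O)C[C@H]2C(C)(C)CCC[C@]12C | intermediate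
14 | (4aS,8aS)-4a,8,8-trimethyl-4-(prop-2-en-1-yl)-4a,5,6,7,8,8a-hexahydronaphthalen-2(1H)-one | C=CCC1=CC(=O)C[C@H]2C(C)(C)CCC[C@]12C | intermediate
15 | lithium 14,15,16,17-tetranorlabda-7,12-dien-7-olate (9α-H) | [Li+].C=CC[C@H]1C=C([O-])C[C@H]2C(C)(C)CCC[C@]12C | intermediate
16 | 17-hydroxy-14,15,16-trinorlabd-12-en-7-one (9α-H; C8 epimers) | C=CC[C@H]1C(CO)C(=O)C[C@H]2C(C)(C)CCC[C@]12C | intermediate
17 | 7-oxo-14,15,16-trinorlabd-12-en-17-yl methanesulfonate (C8 epimers) | C=CC[C@H]1C(COS(C)(=O)=O)C(=O)C[C@H]2C(C)(C)CCC[C@]12C | intermediate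
18 | 14,15,16-trinorlabda-8(17),12-dien-7-one | C=CC[C@H]1C(=C)C(=O)C[C@H]2C(C)(C)CCC[C@]12C | intermediate
19 | 14,15,16-trinorlabda-8(17),12-dien-7β-ol | C=CC[C@H]1C(=C)[C@@H](O)C[C@H]2C(C)(C)CCC[C@]12C | intermediate
20 | methyl 4,4-dimethoxybutanoate | COC(=O)CCC(OC)OC | starting material
21 | 4,4-dimethoxybutanal | O=CCCC(OC)OC | intermediate
22 | 4,4-dimethoxy-2-methylidenebutanal | C=C(C=O)CC(OC)OC | intermediate
23 | 7β-hydroxy-15,15-dimethoxylabda-8(17),12E-dien-16-al | O=C/C(CC(OC)OC)=C/C[C@H]1C(=C)[C@@H](O)C[C@H]2C(C)(C)CCC[C@]12C | intermediate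
24 | 15,15-dimethoxy-7β,16-bis(trimethylsilyloxy)labda-8(17),11E,13(16)E-triene | C[Si](C)(C)O/C=C(CC(OC)OC)/C=C/[C@H]1C(=C)[C@@H](O[Si](C)(C)C)C[C@H]2C(C)(C)CCC[C@]12C | intermediate
25 | 11-bromo-15,15-dimethoxy-7β-(trimethylsilyloxy)labda-8(17),12E-dien-16-al (C11 epimers) | O=C/C(CC(OC)OC)=C/C(Br)[C@H]1C(=C)[C@@H](O[Si](C)(C)C)C[C@H]2C(C)(C)CCC[C@]12C | intermediate
26 | 11-bromo-7β-hydroxylabda-8(17),12E-diene-15,16-dial (C11 epimers) | O=C/C(CC=O)=C/C(Br)[C@H]1C(=C)[C@@H](O)C[C@H]2C(C)(C)CCC[C@]12C | intermediate
27 | (11S)-11-hydroperoxy-7β-hydroxylabda-8(17),12E-diene-15,16-dial | O=C/C(CC=O)=C/[C@H](OO)[C@H]1C(=C)[C@@H](O)C[C@H]2C(C)(C)CCC[C@]12C | intermediate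
28 | CNP0269954.2, (5S,7S,9R,10S,11S,15R)-11,15-epidioxy-7,15-dihydroxylabda-8(17),12E-dien-16-al | C=C1[C@H]([C@@H]2C=C(C=O)C[C@H](O)OO2)[C@@]2(C)CCCC(C)(C)[C@@H]2C[C@@H]1O | target

Total step count: 15. Longest linear sequence: 13 steps (steps 1–9 and 12–15; steps 10 and 11 prepare the metathesis partner).

Steps most likely to fail

Step 15. The substitution at C11 may proceed with inversion of the major bromide rather than with facial control by C9, which would give the C11 epimer; the silver salt and hydrogen peroxide may also oxidize the aldehydes, or the peroxide may fragment once formed. The fallback sets out from 24 and forms the C11–O bond directly: sensitized photooxygenation (O2, visible light, tetraphenylporphyrin, CH2Cl2, −78 °C) should attack C11 of the silyl dienol ether anti to C10 with silyl migration and give (11S)-15,15-dimethoxy-11-(trimethylsilylperoxy)-7β-(trimethylsilyloxy)labda-8(17),12E-dien-16-al F1. Aqueous HCl (0.5 M) in THF then cleaves the silyl groups and the acetal, and the released hydroperoxy dial 27 closes to 28. This variant only serves if attack on the s-trans diene outruns [4+2] addition across C11 and C16, which would lead to the 12Z series.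

Step 3. The naked enolate may add to the aldehyde of a second molecule instead of the phosphonium salt, may be alkylated on oxygen, or may equilibrate to the C8 enolate, which loses acetate; attack syn to the C5 substituent would give the cis-fused ring system. The fallback sets out from 6 and keeps the construction of both ring A bonds in one operation: the enolate (TASF, THF, −40 °C) adds to phenyl vinyl sulfone, and the α-sulfonyl carbanion closes ring A by aldol addition to the C3 aldehyde to give (3R,4aS,8aS)-6-hydroxy-5,5,8a-trimethyl-1-oxo-7-(phenylsulfonyl)decahydronaphthalen-3-yl acetate F2. Acetylation (Ac2O, DMAP, pyridine) gives the 6-acetate, (3R,4aS,8aS)-5,5,8a-trimethyl-1-oxo-7-(phenylsulfonyl)decahydronaphthalene-3,6-diyl diacetate F3, and Julia-type reductive elimination (Na(Hg), Na2HPO4, MeOH/THF, −20 °C) comes back to 10.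

Step 6. During the acid-catalysed dehydration of ketol 13 the terminal alkene may migrate into conjugation, a cationic 1,2-methyl shift from C10 may occur, or the ketol may open by retro-aldol cleavage; in step 5 the Grignard reagent may also eliminate acetate before it adds. The fallback sets out from 11: elimination of acetic acid with DBU (CH2Cl2, rt) gives (4aS,8aS)-5,5,8a-trimethyl-4a,5,6,7,8,8a-hexahydronaphthalen-1(4H)-one F4. 1,2-Addition of CH2=CHCH2MgBr (THF, −78 °C) gives (4aS,8aS)-5,5,8a-trimethyl-1-(prop-2-en-1-yl)-1,4,4a,5,6,7,8,8a-octahydronaphthalen-1-ol F5, and oxidative 1,3-transposition of this tertiary allylic alcohol with pyridinium chlorochromate (C5H5NH+ CrO3Cl−, CH2Cl2, rt) comes back to 14 without a carbocation or a free ketol.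

Further compounds
F1 | step 15 | (11S)-15,15-dimethoxy-11-(trimethylsilylperoxy)-7β-(trimethylsilyloxy)labda-8(17),12E-dien-16-al | O=C/C(CC(OC)OC)=C/[C@H](OO[Si](C)(C)C)[C@H]1C(=C)[C@@H](O[Si](C)(C)C)C[C@H]2C(C)(C)CCC[C@]12C
F2 | step 3 | (3R,4aS,8aS)-6-hydroxy-5,5,8a-trimethyl-1-oxo-7-(phenylsulfonyl)decahydronaphthalen-3-yl acetate (C6 and C7 epimers) | O=C1C[C@H](OC(C)=O)C[C@H]2C(C)(C)C(O)C(S(=O)(=O)c3ccccc3)C[C@]12C
F3 | step 3 | (3R,4aS,8aS)-5,5,8a-trimethyl-1-oxo-7-(phenylsulfonyl)decahydronaphthalene-3,6-diyl diacetate (C6 and C7 epimers) | O=C1C[C@H](OC(C)=O)C[C@H]2C(C)(C)C(OC(C)=O)C(S(=O)(=O)c3ccccc3)C[C@]12C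
F4 | step 6 | (4aS,8aS)-5,5,8a-trimethyl-4a,5,6,7,8,8a-hexahydronaphthalen-1(4H)-one | O=C1C=CC[C@H]2C(C)(C)CCC[C@]12C
F5 | step 6 | (4aS,8aS)-5,5,8a-trimethyl-1-(prop-2-en-1-yl)-1,4,4a,5,6,7,8,8a-octahydronaphthalen-1-ol (C1 epimers) | C=CCC1(O)C=CC[C@H]2C(C)(C)CCC[C@]12C
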